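**Plan**

- Locants: C1 (OAc), C2 (OBz), C3=C4, C5 (OH), C6 (OH and C7H2OBz); the cyclopentadiene carbons are C8 (bonded to C3), C9=C10, C11 (bonded to C4) and C12 (CH2 bridge). Enabling feature: oxygen on C2 and C5 on either side of C3=C4, with C7 on C6 next to C1, makes ring C1–C6 a 2-substituted 1,4-benzoquinone in disguise (C2=O, C5=O, C1=C6) whose unsubstituted C3=C4 is a dienophile.
- Retrosynthesis: C3=C4 is covered again by cyclopentadiene (adds C3–C8 and C4–C11). The ester C–O bonds at O1 and O2 are cut, C1–O and C6–O are cut back to the C1=C6 alkene, and C2–H and C5–H back to two ketones. Last, C3–C8 and C4–C11 are cut by the Diels–Alder transform to the benzoyloxymethyl quinone and cyclopentadiene.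
- Forward: ring C1–C6 is the arene of commercial 2,5-dimethoxybenzyl alcohol. The only ring built is the norbornene (step 4). A temporary cyclic bromo ether (O5–C10) is closed in step 7 and reopened in step 10, and the norbornene is expelled in step 11.
- Stereochemistry: the chiral catalyst sets the absolute configuration in step 4. The folded endo tricycle passes it on: hydride (step 5) and OsO4 (step 8) both arrive from the convex face, putting O2/O5 on one face and O1/O6 on the other. The cycloreversion destroys only the stereocentres C3, C4, C8 and C11.

Key step: step 4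

Assumption: the sense of induction in step 4 is assigned from the accepted binding model of the oxazaborolidinium ion (quinone on its convex face, C3–H towards the ring oxygen, the cis phenyl under C3=C4); if the adduct proved antipodal, the catalyst from (S)-α,α-diphenylprolinol would be used with nothing else changed.

**Route**

Step 1
Reactants: 1 2,5-dimethoxybenzyl alcohol; 2 benzoyl chloride
Product: 3 2,5-dimethoxybenzyl benzoate
Conditions: Et3N, DMAP (cat.), CH2Cl2, 0 °C to rt
Reagents that add atoms: none
Why: DMAP-catalysed O-acylation (esterification) of a primary benzylic alcohol with an acid chloride is fast and clean; no stereocentre is formed.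

Step 2
Reactants: 3 2,5-dimethoxybenzyl benzoate
Product: 4 (3,6-dioxocyclohexa-1,4-dien-1-yl)methyl benzoate
Conditions: (NH4)2Ce(NO3)6 (2.5 equiv), MeCN/H2O, 0 °C
Reagents that add atoms: water, O
Why: Oxidative demethylation of a 1,4-dimethoxyarene to the 1,4-benzoquinone by tetravalent cerium goes through the arene radical cation, water supplies both carbonyl oxygens, and the benzylic ester is inert; no stereocentre is formed.

Step 3
Reactants: 5 dicyclopentadiene
Product: 6 cyclopentadiene
Conditions: neat, 170–180 °C, distillation through a short column, receiver at −78 °C, used at once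
Reagents that add atoms: none
Why: Thermal retro-Diels–Alder cracking splits each molecule of the dimer into two molecules of the monomer, which is distilled off as it forms and used cold before it dimerises again; no stereocentre is formed.

Step 4
Reactants: 4 (3,6-dioxocyclohexa-1,4-dien-1-yl)methyl benzoate; 6 cyclopentadiene
Product: 7 endo cyclopentadiene adduct of the quinone at C3=C4
Conditions: oxazaborolidine from (R)-α,α-diphenylprolinol and o-tolylboroxine (20 mol%), Tf2NH (18 mol%), 6 (3 equiv), CH2Cl2, −78 °C; Et3N quench
Reagents that add atoms: none
Why: The protonated oxazaborolidine should bind the quinone at O2, the carbonyl oxygen flanked by two α-C–H groups and remote from the C6 side chain, with C3–H held against the ring oxygen of the catalyst, which lowers the LUMO at C3=C4 and lays that alkene over the cis phenyl group. Cyclopentadiene then adds to the uncovered face in a concerted, asynchronous [4+2] cycloaddition (C4–C11 leading), the closest known reaction type being the oxazaborolidinium-catalysed Diels–Alder reaction of substituted 1,4-benzoquinones with cyclopentadiene. The one ring that closes, the six-membered ring C3–C4–C11–C10=C9–C8 of the norbornene (bridged by C12), forms by suprafacial [4π+2π] closure through the endo transition state. C3 and C4 (cis hydrogens) follow from suprafacial addition to the cis alkene, C8 and C11 relative to them from the endo preference of the diene for the face over the enedione carbonyls, and the absolute sense from the phenyl group of the catalyst. The step needs site selectivity (C3=C4, not C1=C6), secured by the C7 substituent that hinders and deactivates C1=C6; endo selectivity, secured by secondary overlap at −78 °C; and a single orientation of the quinone on the catalyst, secured by the steric difference between O2 (two α-H) and O5 (α-substituent).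

Step 5
Reactants: 7 endo cyclopentadiene adduct
Product: 8 endo,endo-2,5-diol
Conditions: NaBH4, CeCl3·7H2O, MeOH/CH2Cl2, −78 °C
Reagents that add atoms: none
Why: Luche 1,2-reduction: the cerium-modified borohydride should attack both enedione carbonyls directly and only from the open convex face of the folded tricycle, so the new carbinol centres C2 and C5 both carry OH on the concave face.

Step 6
Reactants: 8 endo,endo-2,5-diol; 2 benzoyl chloride (1.05 equiv, added slowly)
Product: 9 2-O-benzoate with C5–OH free
Conditions: pyridine, CH2Cl2, −40 to −20 °C
Reagents that add atoms: none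
Why: Kinetic mono-O-benzoylation: both carbinols adjoin the ring fusion, but C5–OH also has the C7-bearing C6 beside it whereas C2–OH has only C1–H on its other side, so the acid chloride should acylate O2 first at low temperature with a weak base that does not trigger acyl migration; no stereocentre is formed.

Step 7
Reactants: 9 2-O-benzoate
Product: 10 cage bromo ether (O5–C10, Br on C9)
Conditions: NBS (1.1 equiv), CH2Cl2, 0 °C, dark
Reagents that add atoms: N-bromosuccinimide, O=C1CCC(=O)N1Br
Why: Bromoetherification: Br+ should add to the exo face of the strained, electron-rich norbornene alkene and the endo C5–OH open the bromonium ion at C10 from inside (5-exo closure, anti addition: Br exo at C9, O endo at C10); this ties up C5–OH and removes the one alkene that would outrun C1=C6 towards OsO4, while the less reactive C1=C6 stays untouched.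

Step 8
Reactants: 10 cage bromo ether
Product: 11 1,6-diol
Conditions: OsO4 (5 mol%), N-methylmorpholine N-oxide (2 equiv), acetone/H2O, rt to 40 °C
Reagents that add atoms: osmium tetroxide, O=[Os](=O)(=O)=O; N-methylmorpholine N-oxide, C[N+]1([O-])CCOCC1; water, O
Why: Upjohn cis-dihydroxylation (suprafacial [3+2] addition of OsO4) of the one remaining alkene from the convex face, anti to both allylic oxygens on C2 and C5 and away from the cage, should set C1–OH and C6–OH cis to each other and trans to O2 and O5.

Step 9
Reactants: 11 1,6-diol
Product: 12 1-O-acetate
Conditions: Ac2O, pyridine, DMAP (cat.), CH2Cl2, 0 °C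
Reagents that add atoms: acetic anhydride, CC(=O)OC(C)=O
Why: Pyridine/DMAP acetylation should esterify the secondary C1–OH while the tertiary C6–OH does not react under these conditions; no stereocentre is touched.

Step 10
Reactants: 12 1-O-acetate
Product: 13 norbornene-masked target
Conditions: Zn dust (activated, excess), AcOH, THF/EtOH, 60 °C
Reagents that add atoms: none
Why: Zinc-mediated reductive β-elimination of the β-bromo ether (Boord-type) should regenerate C9=C10 and release C5–OH with its C–O bond, and so its configuration, intact; esters and the tertiary alcohol are inert to zinc in acetic acid.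

Step 11
Reactants: 13 norbornene-masked target
Product: 14 HY-N2634
Conditions: Ph2O, 250 °C, N2 stream, about 30 min
Reagents that add atoms: none
Why: Thermal retro-Diels–Alder reaction should expel cyclopentadiene (swept out in the gas stream) and unveil C3=C4; only the auxiliary centres C3, C4, C8 and C11 disappear, and the four carbinol centres are not involved.

**Compound list**

1 | 2,5-dimethoxybenzyl alcohol | COc1ccc(OC)c(CO)c1 | starting material
2 | benzoyl chloride | O=C(Cl)c1ccccc1 | starting material
3 | 2,5-dimethoxybenzyl benzoate | COc1ccc(OC)c(COC(=O)c2ccccc2)c1 | intermediate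
4 | (3,6-dioxocyclohexa-1,4-dien-1-yl)methyl benzoate | O=C1C=CC(=O)C(COC(=O)c2ccccc2)=C1 | intermediate
5 | dicyclopentadiene (commercial endo dimer, racemic, drawn without descriptors) | C1C=CC2C1C1CC2C=C1 | starting material
6 | cyclopentadiene | C1=CC=CC1 | intermediate
7 | (5,8-dioxo-1,4,4a,5,8,8a-hexahydro-1,4-methanonaphthalen-6-yl)methyl benzoate, endo adduct: H-3 and H-4 cis and exo on the norbornene, enedione ring under C9=C10; seen from the H-3/H-4 (convex) face, C1 to C6 run clockwise | O=C1C=C(COC(=O)c2ccccc2)C(=O)[C@@H]4[C@H]1[C@@H]3C=C[C@H]4C3 | intermediate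
8 | 7 with both ketones reduced: C2–OH and C5–OH on the concave (endo) face, cis to the C3–C8 and C4–C11 bonds; C7 benzoate kept | O[C@H]1C=C(COC(=O)c2ccccc2)[C@@H](O)[C@@H]4[C@H]1[C@@H]3C=C[C@H]4C3 | intermediate
9 | 8 benzoylated at O2 (C5–OH free) | O=C(c5ccccc5)O[C@H]1C=C(COC(=O)c2ccccc2)[C@@H](O)[C@@H]4[C@H]1[C@@H]3C=C[C@H]4C3 | intermediate
10 | cage bromo ether of 9: O5 bonded to C10 (endo), Br on C9 (exo), C1=C6 intact | O=C(c5ccccc5)O[C@H]1C=C(COC(=O)c2ccccc2)[C@H]6O[C@H]7[C@H](Br)[C@@H]3C[C@H]7[C@H]6[C@H]13 | intermediate
11 | 10 with C1–OH and C6–OH on the convex face (cis to each other and to H-3/H-4, trans to O2 and O5) | O=C(c5ccccc5)O[C@H]1[C@H](O)[C@@](O)(COC(=O)c2ccccc2)[C@H]6O[C@H]7[C@H](Br)[C@@H]3C[C@H]7[C@H]6[C@H]13 | intermediate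
12 | 11 acetylated at O1 (tertiary C6–OH free) | O=C(c5ccccc5)O[C@H]1[C@H](OC(C)=O)[C@@](O)(COC(=O)c2ccccc2)[C@H]6O[C@H]7[C@H](Br)[C@@H]3C[C@H]7[C@H]6[C@H]13 | intermediate
13 | endo cyclopentadiene adduct of the target across C3=C4 (12 with C9=C10 restored and C5–OH free) | O=C(c5ccccc5)O[C@H]1[C@H](OC(C)=O)[C@@](O)(COC(=O)c2ccccc2)[C@@H](O)[C@@H]4[C@H]1[C@@H]3C=C[C@H]4C3 | intermediate
14 | HY-N2634, (1S,2R,5S,6R)-1-acetoxy-2-benzoyloxy-6-(benzoyloxymethyl)cyclohex-3-ene-5,6-diol (locants as above) | CC(=O)O[C@H]1[C@H](OC(=O)c2ccccc2)C=C[C@H](O)[C@]1(O)COC(=O)c1ccccc1 | target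

**Count and risks**

Total steps: 11. Longest linear sequence: 10 (steps 1, 2 and 4 to 11; step 3 only supplies the diene).

Step 6, loss of site selectivity in the mono-acylation (acylation at O5, double acylation, or base-induced benzoyl migration from O7 to O5). The two secondary hydroxyls would then be told apart by a tether instead of by rate. Setting out from 8, methanolysis of the C7 benzoate (K2CO3, MeOH, 0 °C) would give the 2,5,7-triol F1. 2,2-Dimethoxypropane with pyridinium p-toluenesulfonate can close a six-membered acetonide only across O5 and O7 (on C5–C6–C7), giving the O5,O7-isopropylidene alcohol F2 with O2–H alone free. Benzoylation (2, pyridine, DMAP) would give the acetonide benzoate F3, and aqueous acetic acid would remove the acetal to give the 2-O-benzoyl 5,7-diol F4. Benzoyl chloride 2 with 2,4,6-collidine at −40 °C should then acylate the primary allylic O7–H in preference to the hindered endo O5–H, which brings the sequence back to 9.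

Step 11, thermal damage during cycloreversion (slow loss of cyclopentadiene from a tricycle that releases an unconjugated alkene, competing with [3,3] transposition of the C2 benzoate or acyl migration in the product at 250 °C). The oxidation level at C5 would be changed for the thermolysis. Setting out from 13, Dess–Martin periodinane would oxidise C5–OH to the tricyclic 5-ketone F5. Its cycloreversion sets C3=C4 free in conjugation with C5=O and should therefore run in refluxing 1,2-dichlorobenzene (about 180 °C), giving the cyclohexenone F6. Hydroxyl-directed 1,2-reduction with Me4NBH(OAc)3 (MeCN/AcOH, −30 °C), in which the acetoxyborohydride bound to the tertiary O6 delivers hydride to C5 on the face of O6, should place C5–OH trans to C6–OH and return the route to 14.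

Step 4, erosion of enantioselectivity (catalyst bound at O5 or tied up by the benzoate carbonyl, or uncatalysed background addition). The adduct would then be made racemic and resolved enzymatically. Setting out from 4 and 6, uncatalysed addition in CH2Cl2 at 0 °C would give the endo adduct as the racemate, 7 together with its antipode ent-7 F7. Reduction as in step 5 would give 8 together with ent-8 F8. Lipase from Burkholderia cepacia with vinyl acetate in tert-butyl methyl ether should, by the empirical size rule for lipase acylation of secondary carbinols (large group the ring-fusion carbon, medium group C1–H), acetylate the unhindered O2–H of ent-8 to the 2-O-acetate of ent-8 F9. It should leave 8 as the diol, because its O2–H has the slow-reacting configuration and its O5–H is flanked on both sides. Chromatography separates the two and 8 rejoins the route.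

Further compounds

F1 | step 6 | 2,5,7-triol (8 without the C7 benzoyl group) | O[C@H]1C=C(CO)[C@@H](O)[C@@H]4[C@H]1[C@@H]3C=C[C@H]4C3
F2 | step 6 | O5,O7-isopropylidene acetal of F1 (O2–H free) | O[C@H]1C=C5COC(C)(C)O[C@H]5[C@@H]4[C@H]1[C@@H]3C=C[C@H]4C3
F3 | step 6 | 2-O-benzoate of F2 | O=C(c2ccccc2)O[C@H]1C=C5COC(C)(C)O[C@H]5[C@@H]4[C@H]1[C@@H]3C=C[C@H]4C3
F4 | step 6 | 2-O-benzoyl 5,7-diol | O=C(c2ccccc2)O[C@H]1C=C(CO)[C@@H](O)[C@@H]4[C@H]1[C@@H]3C=C[C@H]4C3
F5 | step 11 | tricyclic 5-ketone (13 with C5=O) | O=C(c5ccccc5)O[C@H]1[C@H](OC(C)=O)[C@@](O)(COC(=O)c2ccccc2)C(=O)[C@@H]4[C@H]1[C@@H]3C=C[C@H]4C3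
F6 | step 11 | cyclohexenone (14 with C5=O) | CC(=O)O[C@H]1[C@H](OC(=O)c2ccccc2)C=CC(=O)[C@]1(O)COC(=O)c1ccccc1
F7 | step 4 | ent-7 | O=C1C=C(COC(=O)c2ccccc2)C(=O)[C@H]4[C@@H]1[C@H]3C=C[C@@H]4C3
F8 | step 4 | ent-8 | O[C@@H]1C=C(COC(=O)c2ccccc2)[C@H](O)[C@H]4[C@@H]1[C@H]3C=C[C@@H]4C3
F9 | step 4 | 2-O-acetate of ent-8 | CC(=O)O[C@@H]1C=C(COC(=O)c2ccccc2)[C@H](O)[C@H]4[C@@H]1[C@H]3C=C[C@@H]4C3
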